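Ring B of the target carries the C8 tertiary hydroxyl (with methyl C17) and the C5 ring-fusion hydrogen para to each other on the α face. The route reads C5–C8 as a 2-methylfuran whose oxygen is kept as that hydroxyl. One Lewis-acid-promoted intramolecular furan Diels–Alder reaction of a furyl ester bearing a four-carbon-tethered (E)-β-methyl enal forms C5–C10 and C8–C9, closes rings A and B as an oxygen-bridged octalin, and sets C8, C9 and C10 relative to the bridge under control of the single stereocentre at C4. Enolate-triggered bridge opening, reductive methylation at C4 and a B-alkyl Suzuki coupling with a glyceraldehyde-derived alkenyl triflate complete the labdane.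

Key step: step 9

Remark: labdane numbering is used for the ring carbons (C1–C10 decalin, C11 on C9, C17 methyl on C8, C20 methyl on C10); α is the face of H-5 and the C8 oxygen, β the face of the C20 methyl.
Assumption: the (S,S)-antipode of the chiral tetramine in step 5 is taken to give the 2R acid, by analogy with the sense known for phenylacetic acid; the antipode is exchanged if a first correlation shows otherwise.

Step 1
Reactants: 1 5-chloropent-1-yne
Product: 4 (2E)-6-chloro-3-methylhex-2-en-1-ol, via alkenyldimethylalane 2 (not isolated), via lithium alkenylalanate 3 (not isolated)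
Conditions: AlMe3 (2 equiv), Cp2ZrCl2 (0.2 equiv), CH2Cl2, 0 °C → rt; excess AlMe3 removed in vacuo; n-BuLi, hexane–THF, −78 → 0 °C; (CH2O)n, rt; aq. HCl
Reagents that add atoms: trimethylaluminium (C[Al](C)C); formaldehyde as paraformaldehyde (C=O)
Why: Negishi carboalumination adds methyl and aluminium syn across the terminal alkyne (methyl to the internal carbon) and the alanate is hydroxymethylated with retention, so the trisubstituted alkene should form as the E isomer only, the primary chloride being inert.

Step 2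
Reactants: 4 (2E)-6-chloro-3-methylhex-2-en-1-ol
Product: 6 tert-butyl{[(2E)-6-iodo-3-methylhex-2-en-1-yl]oxy}dimethylsilane, via chloro silyl ether 5 (not isolated)
Conditions: TBSCl, imidazole, DMF, rt; then NaI, 70 °C
Reagents that add atoms: tert-butyldimethylsilyl chloride (CC(C)(C)[Si](C)(C)Cl); sodium iodide ([Na+].[I-])
Why: Silylation of the primary allylic alcohol followed in the same flask by Finkelstein exchange gives a base-stable iodide reactive enough for a low-temperature enolate alkylation.

Step 3
Reactants: 7 2-methylfuran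
Product: 8 ethyl 2-(5-methylfuran-2-yl)acetate
Conditions: ICH2CO2Et, FeSO4·7H2O (cat.), 30% H2O2, DMSO, rt (7 in excess)
Reagents that add atoms: ethyl iodoacetate (CCOC(=O)CI)
Why: Homolytic aromatic substitution under Fenton conditions: the electrophilic ethoxycarbonylmethyl radical released from the iodide adds to the free α-position of the electron-rich furan and the adduct radical is oxidised back to the heteroarene.

Step 4
Reactants: 8 ethyl 2-(5-methylfuran-2-yl)acetate
Product: 9 2-(5-methylfuran-2-yl)acetic acid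
Conditions: LiOH·H2O, THF–H2O, rt; cold dilute HCl to pH 3
Reagents that add atoms: lithium hydroxide ([Li+].[OH-])
Why: Saponification of an unhindered ester, with brief cold acidification to spare the acid-sensitive dialkylfuran.

Step 5
Reactants: 9 2-(5-methylfuran-2-yl)acetic acid; 6 tert-butyl{[(2E)-6-iodo-3-methylhex-2-en-1-yl]oxy}dimethylsilane
Product: 11 (2R,6E)-8-[(tert-butyldimethylsilyl)oxy]-6-methyl-2-(5-methylfuran-2-yl)oct-6-enoic acid, via dilithium enediolate 10 (not isolated)
Conditions: (S,S)-N1,N3-bis[1-phenyl-2-(piperidin-1-yl)ethyl]propane-1,3-diamine (1.03 equiv), n-BuLi (4.0 equiv), THF, 0 °C; 6, −78 °C; cold 0.5 M HCl, amine recovered from the aqueous phase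
Reagents that add atoms: none
Why: Enantioselective enediolate alkylation of an arylacetic acid directed by a chiral lithium amide: the dilithium enediolate sits in a mixed aggregate with the C2-symmetric dilithium amide, which exposes one face to the primary iodide and should set C4 as R without an auxiliary to attach or remove.

Step 6
Reactants: 11 (2R,6E)-8-[(tert-butyldimethylsilyl)oxy]-6-methyl-2-(5-methylfuran-2-yl)oct-6-enoic acid
Product: 12 methyl (2R,6E)-8-[(tert-butyldimethylsilyl)oxy]-6-methyl-2-(5-methylfuran-2-yl)oct-6-enoate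
Conditions: TMSCHN2, PhMe–MeOH, 0 °C
Reagents that add atoms: trimethylsilyldiazomethane (C[Si](C)(C)C=[N+]=[N-])
Why: Diazoalkane esterification is neutral and fast, so the doubly activated C4 stereocentre never meets base.

Step 7
Reactants: 12 methyl (2R,6E)-8-[(tert-butyldimethylsilyl)oxy]-6-methyl-2-(5-methylfuran-2-yl)oct-6-enoate
Product: 13 methyl (2R,6E)-8-hydroxy-6-methyl-2-(5-methylfuran-2-yl)oct-6-enoate
Conditions: HF·pyridine, THF–pyridine, 0 °C → rt
Reagents that add atoms: none
Why: Buffered fluoride desilylation of the primary silyl ether leaves the epimerisable ester, the furan and the alkene geometry untouched.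

Step 8
Reactants: 13 methyl (2R,6E)-8-hydroxy-6-methyl-2-(5-methylfuran-2-yl)oct-6-enoate
Product: 14 methyl (2R,6E)-6-methyl-2-(5-methylfuran-2-yl)-8-oxooct-6-enoate
Conditions: MnO2, CH2Cl2, rt
Reagents that add atoms: none
Why: Heterogeneous MnO2 oxidation is selective for the allylic alcohol and needs no base, so the E-enal should form without E/Z isomerisation or epimerisation at C4.

Step 9
Reactants: 14 methyl (2R,6E)-6-methyl-2-(5-methylfuran-2-yl)-8-oxooct-6-enoate
Product: 15 methyl (1R,2R,6R,7R,8R)-7-formyl-6,8-dimethyl-11-oxatricyclo[6.2.1.0^1,6]undec-9-ene-2-carboxylate (5α,8α-oxygen-bridged octalin; C6=C7; C9 formyl β; C10 methyl β; C4 ester α)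
Conditions: MeAlCl2 (1.1–1.5 equiv), CH2Cl2, −78 °C; Et3N then aq. NaHCO3 at −78 °C; cold work-up, used at once
Reagents that add atoms: none
Why: MeAlCl2 binds the formyl oxygen and lowers the LUMO of the E-enal, which adds across C5 and C8 of the furan in an asynchronous concerted [4+2] process in which the C5–C10 bond (nucleophilic furan α-carbon to enal β-carbon) is the more advanced. The closest known reaction type is the alkylaluminium-chloride-promoted intramolecular Diels–Alder reaction of furans carrying tethered enones or enals. Ring B (C5–C6–C7–C8–C9–C10) closes by the cycloaddition itself and is spanned by the furan oxygen, while ring A (C1–C5, C10) closes through the four-carbon tether in a chair-like array, the short tether being able to link the bridgehead only to the exo position. C5 and C8 are tied to one face by the oxygen bridge; C9 and C10 follow from suprafacial addition to the E-alkene, so with the tether exo the formyl group and the C10 methyl are both endo, anti to the bridge; the absolute sense of all four comes from C4, whose ester lies pseudo-equatorial and anti to the forming C5–C10 bond while H-4 eclipses the furan C6–H (least allylic 1,3-strain), exposing one furan face. The step needs exo-tether, endo-formyl and furan-face selectivity: the first is geometric, the second is fixed by the alkene geometry from step 1, the third by the R centre from step 5, and the low temperature plus the stronger binding of the Lewis acid to the saturated aldehyde of the adduct should hold the equilibrium on the product side.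

Step 10
Reactants: 15 oxygen-bridged octalin aldehyde
Product: 16 methyl (1R,2R,6R,7R,8R)-7-formyl-6,8-dimethyl-11-oxatricyclo[6.2.1.0^1,6]undecane-2-carboxylate
Conditions: H2 (1 atm), 10% Pd/C, EtOAc, 0 °C
Reagents that add atoms: none
Why: Catalytic hydrogenation of the strained, exposed C6=C7 bond is fast while the aldehyde is inert, and it removes the retro-Diels–Alder pathway for good.

Step 11
Reactants: 16 saturated oxygen-bridged aldehyde
Product: 17 methyl (1R,2R,6R,7R,8R)-7-ethenyl-6,8-dimethyl-11-oxatricyclo[6.2.1.0^1,6]undecane-2-carboxylate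
Conditions: Cp2Ti(μ-Cl)(μ-CH2)AlMe2 (1.1 equiv), pyridine (cat.), THF–PhMe, −40 → 0 °C; aq. NaOH
Reagents that add atoms: Tebbe reagent (C[Al-]1(C)C[Ti]([Cl+]1)(C1C=CC=C1)C1C=CC=C1)
Why: Tebbe methylenation is non-basic, so neither C9 epimerisation nor β-elimination of the C8 oxygen can start, and one equivalent at low temperature should take the aldehyde in preference to the ester.

Step 12
Reactants: 17 oxygen-bridged vinyl ester
Product: 19 methyl (4aR,5R,6R)-5-ethenyl-6-hydroxy-4a,6-dimethyl-2,3,4,4a,5,6,7,8-octahydronaphthalene-1-carboxylate (C4=C5 enoate, 8α-OH), via lithium ester enolate 18 (not isolated)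
Conditions: LiN(iPr)2 (1.1 equiv), THF, −78 → −20 °C; aq. NH4Cl
Reagents that add atoms: none
Why: E1cB elimination: the C4 ester enolate is aligned with the axial C5–O bond and expels the bridging oxygen, releasing the strain of the oxabicycle and giving the conjugated enoate with the free 8α-hydroxyl, C8, C9 and C10 untouched.

Step 13
Reactants: 19 hydroxy enoate
Product: 21 methyl (1S,4aS,5R,6R,8aR)-5-ethenyl-6-hydroxy-1,4a,6-trimethyldecahydronaphthalene-1-carboxylate, via dilithium alkoxide enolate 20 (not isolated)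
Conditions: Li (2.2 equiv), NH3(l)–THF, −78 °C; MeI (excess), −78 → −33 °C; NH4Cl
Reagents that add atoms: iodomethane (CI)
Why: Dissolving-metal reductive alkylation: two-electron reduction of the enoate with protonation of C5 from the α face (the C8 hydroxyl as the one proton donor) should give the trans ring fusion as in octalone reductions, and the C4 ester enolate is methylated from the equatorial α face, away from the axial C20 methyl, leaving the ester axial (β).

Step 14
Reactants: 22 (R)-2,2-dimethyl-1,3-dioxolane-4-carbaldehyde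
Product: 23 1-[(4R)-2,2-dimethyl-1,3-dioxolan-4-yl]ethan-1-ol (carbinol epimers)
Conditions: MeMgBr, THF, −78 → 0 °C; aq. NH4Cl
Reagents that add atoms: methylmagnesium bromide (C[Mg]Br)
Why: Grignard addition to the aldehyde; the new carbinol centre is removed in the next step, so its configuration does not matter.

Step 15
Reactants: 23 1-[(4R)-2,2-dimethyl-1,3-dioxolan-4-yl]ethan-1-ol
Product: 24 1-[(4R)-2,2-dimethyl-1,3-dioxolan-4-yl]ethan-1-one
Conditions: Dess–Martin periodinane, NaHCO3, CH2Cl2, 0 °C → rt
Reagents that add atoms: none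
Why: Buffered Dess–Martin oxidation should give the methyl ketone without epimerising the α-alkoxy centre.

Step 16
Reactants: 24 1-[(4R)-2,2-dimethyl-1,3-dioxolan-4-yl]ethan-1-one
Product: 26 1-[(4R)-2,2-dimethyl-1,3-dioxolan-4-yl]ethenyl trifluoromethanesulfonate, via potassium enolate 25 (not isolated)
Conditions: KN(SiMe3)2, THF, −78 °C; N-(5-chloropyridin-2-yl)triflimide, −78 → −40 °C
Reagents that add atoms: N-(5-chloropyridin-2-yl)-bis(trifluoromethanesulfonyl)imide (O=S(=O)(N(c1ccc(Cl)cn1)S(=O)(=O)C(F)(F)F)C(F)(F)F)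
Why: Kinetic enolisation by the hindered amide occurs at the methyl group, not at the oxygenated methine, and O-triflation of that enolate gives the 1,1-disubstituted alkenyl triflate with the future C14 centre intact.

Step 17
Reactants: 21 methyl 8α-hydroxy-13,14,15,16-tetranorlabd-11-en-19-oate (name as in step 13); 26 1-[(4R)-2,2-dimethyl-1,3-dioxolan-4-yl]ethenyl trifluoromethanesulfonate
Product: 28 methyl (1S,4aS,5R,6R,8aR)-5-{3-[(4S)-2,2-dimethyl-1,3-dioxolan-4-yl]but-3-en-1-yl}-6-hydroxy-1,4a,6-trimethyldecahydronaphthalene-1-carboxylate, via B-alkyl-9-BBN 27 (not isolated)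
Conditions: 9-BBN dimer, THF, rt → 50 °C; then 3 M aq. K3PO4, 26, Pd(dppf)Cl2 (5 mol %), AsPh3, DMF, rt → 45 °C
Reagents that add atoms: none
Why: Anti-Markovnikov hydroboration of the monosubstituted C11=C12 alkene followed by B-alkyl Suzuki–Miyaura coupling with the alkenyl triflate forms C12–C13 and brings in the exocyclic methylene and the C14 stereocentre together.

Step 18
Reactants: 28 acetonide methyl ester
Product: 29 (1S,4aS,5R,6R,8aR)-5-{3-[(4S)-2,2-dimethyl-1,3-dioxolan-4-yl]but-3-en-1-yl}-6-hydroxy-1,4a,6-trimethyldecahydronaphthalene-1-carboxylic acid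
Conditions: n-PrSLi (from n-PrSH, n-BuLi), HMPA, rt; cold 0.5 M HCl to pH 4
Reagents that add atoms: none
Why: SN2 demethylation: the soft thiolate attacks the ester methyl group, which cleaves the axial neopentyl C19 ester that resists acyl-oxygen saponification.

Step 19
Reactants: 29 acetonide acid
Product: 30 (1S,4aS,5R,6R,8aR)-5-[(4S)-4,5-dihydroxy-3-methylidenepentyl]-6-hydroxy-1,4a,6-trimethyldecahydronaphthalene-1-carboxylic acid (CNP0216809.1)
Conditions: AcOH–H2O (4:1), 40 °C
Reagents that add atoms: none
Why: Mild acid hydrolysis of the terminal acetonide should proceed without dehydrating the tertiary C8 alcohol or protonating the 13(16)-alkene.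

Compound list
1 | 5-chloropent-1-yne | C#CCCCCl | starting material
2 | [(1E)-5-chloro-2-methylpent-1-en-1-yl]dimethylalane | C[Al](C)/C=C(\C)CCCCl | intermediate
3 | lithium butyl[(1E)-5-chloro-2-methylpent-1-en-1-yl]dimethylalanate | [Li+].CCCC[Al-](C)(C)/C=C(\C)CCCCl | intermediate
4 | (2E)-6-chloro-3-methylhex-2-en-1-ol | OC/C=C(\C)CCCCl | intermediate
5 | tert-butyl{[(2E)-6-chloro-3-methylhex-2-en-1-yl]oxy}dimethylsilane | CC(C)(C)[Si](C)(C)OC/C=C(\C)CCCCl | intermediate
6 | tert-butyl{[(2E)-6-iodo-3-methylhex-2-en-1-yl]oxy}dimethylsilane | CC(C)(C)[Si](C)(C)OC/C=C(\C)CCCI | intermediate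
7 | 2-methylfuran | Cc1ccco1 | starting material
8 | ethyl 2-(5-methylfuran-2-yl)acetate | CCOC(=O)Cc1ccc(C)o1 | intermediate
9 | 2-(5-methylfuran-2-yl)acetic acid | Cc1ccc(CC(=O)O)o1 | intermediate
10 | dilithium 2-(5-methylfuran-2-yl)ethene-1,1-diolate | [Li+].[Li+].Cc1ccc(C=C([O-])[O-])o1 | intermediate
11 | (2R,6E)-8-[(tert-butyldimethylsilyl)oxy]-6-methyl-2-(5-methylfuran-2-yl)oct-6-enoic acid | Cc1ccc(o1)[C@H](C(=O)O)CCC/C(C)=C/CO[Si](C)(C)C(C)(C)C | intermediate
12 | methyl (2R,6E)-8-[(tert-butyldimethylsilyl)oxy]-6-methyl-2-(5-methylfuran-2-yl)oct-6-enoate | Cc1ccc(o1)[C@H](C(=O)OC)CCC/C(C)=C/CO[Si](C)(C)C(C)(C)C | intermediate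
13 | methyl (2R,6E)-8-hydroxy-6-methyl-2-(5-methylfuran-2-yl)oct-6-enoate | Cc1ccc(o1)[C@H](C(=O)OC)CCC/C(C)=C/CO | intermediate
14 | methyl (2R,6E)-6-methyl-2-(5-methylfuran-2-yl)-8-oxooct-6-enoate | Cc1ccc(o1)[C@H](C(=O)OC)CCC/C(C)=C/C=O | intermediate
15 | methyl (1R,2R,6R,7R,8R)-7-formyl-6,8-dimethyl-11-oxatricyclo[6.2.1.0^1,6]undec-9-ene-2-carboxylate | O=C[C@@H]1[C@@]2(C)CCC[C@@H](C(=O)OC)[C@]23C=C[C@@]1(C)O3 | intermediate
16 | methyl (1R,2R,6R,7R,8R)-7-formyl-6,8-dimethyl-11-oxatricyclo[6.2.1.0^1,6]undecane-2-carboxylate | O=C[C@@H]1[C@@]2(C)CCC[C@@H](C(=O)OC)[C@]23CC[C@@]1(C)O3 | intermediate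
17 | methyl (1R,2R,6R,7R,8R)-7-ethenyl-6,8-dimethyl-11-oxatricyclo[6.2.1.0^1,6]undecane-2-carboxylate | C=C[C@@H]1[C@@]2(C)CCC[C@@H](C(=O)OC)[C@]23CC[C@@]1(C)O3 | intermediate
18 | lithium ester enolate of 17 (C4=C(OMe)OLi, bridge intact) | [Li+].C=C[C@@H]1[C@@]2(C)CCCC(=C([O-])OC)[C@]23CC[C@@]1(C)O3 | intermediate
19 | methyl (4aR,5R,6R)-5-ethenyl-6-hydroxy-4a,6-dimethyl-2,3,4,4a,5,6,7,8-octahydronaphthalene-1-carboxylate | C=C[C@@H]1[C@@]2(C)CCCC(C(=O)OC)=C2CC[C@@]1(C)O | intermediate
20 | dilithium C8-alkoxide C4-ester enolate (5α-H, trans-fused) | [Li+].[Li+].C=C[C@@H]1[C@@]2(C)CCCC(=C([O-])OC)[C@@H]2CC[C@@]1(C)[O-] | intermediate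
21 | methyl (1S,4aS,5R,6R,8aR)-5-ethenyl-6-hydroxy-1,4a,6-trimethyldecahydronaphthalene-1-carboxylate | C=C[C@@H]1[C@@]2(C)CCC[C@](C)(C(=O)OC)[C@@H]2CC[C@@]1(C)O | intermediate
22 | (R)-2,2-dimethyl-1,3-dioxolane-4-carbaldehyde | O=C[C@H]1COC(C)(C)O1 | starting material
23 | 1-[(4R)-2,2-dimethyl-1,3-dioxolan-4-yl]ethan-1-ol (carbinol epimers) | CC(O)[C@H]1COC(C)(C)O1 | intermediate
24 | 1-[(4R)-2,2-dimethyl-1,3-dioxolan-4-yl]ethan-1-one | CC(=O)[C@H]1COC(C)(C)O1 | intermediate
25 | potassium 1-[(4R)-2,2-dimethyl-1,3-dioxolan-4-yl]ethen-1-olate | [K+].C=C([O-])[C@H]1COC(C)(C)O1 | intermediate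
26 | 1-[(4R)-2,2-dimethyl-1,3-dioxolan-4-yl]ethenyl trifluoromethanesulfonate | C=C(OS(=O)(=O)C(F)(F)F)[C@H]1COC(C)(C)O1 | intermediate
27 | methyl (1S,4aS,5R,6R,8aR)-5-[2-(9-borabicyclo[3.3.1]nonan-9-yl)ethyl]-6-hydroxy-1,4a,6-trimethyldecahydronaphthalene-1-carboxylate | C(C[C@@H]1[C@@]2(C)CCC[C@](C)(C(=O)OC)[C@@H]2CC[C@@]1(C)O)B1C2CCCC1CCC2 | intermediate
28 | methyl (1S,4aS,5R,6R,8aR)-5-{3-[(4S)-2,2-dimethyl-1,3-dioxolan-4-yl]but-3-en-1-yl}-6-hydroxy-1,4a,6-trimethyldecahydronaphthalene-1-carboxylate | C=C(CC[C@@H]1[C@@]2(C)CCC[C@](C)(C(=O)OC)[C@@H]2CC[C@@]1(C)O)[C@H]1COC(C)(C)O1 | intermediate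
29 | (1S,4aS,5R,6R,8aR)-5-{3-[(4S)-2,2-dimethyl-1,3-dioxolan-4-yl]but-3-en-1-yl}-6-hydroxy-1,4a,6-trimethyldecahydronaphthalene-1-carboxylic acid | C=C(CC[C@@H]1[C@@]2(C)CCC[C@](C)(C(=O)O)[C@@H]2CC[C@@]1(C)O)[C@H]1COC(C)(C)O1 | intermediate
30 | (1S,4aS,5R,6R,8aR)-5-[(4S)-4,5-dihydroxy-3-methylidenepentyl]-6-hydroxy-1,4a,6-trimethyldecahydronaphthalene-1-carboxylic acid | C=C(CC[C@@H]1[C@@]2(C)CCC[C@](C)(C(=O)O)[C@@H]2CC[C@@]1(C)O)[C@H](O)CO | target

Total step count: 19. Longest linear sequence: 14 steps (3–13, then 17–19; equally long through 1, 2, 5–13, 17–19).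

Steps most likely to fail

1. Step 9 (cycloaddition). The adduct may revert to the furan during reaction or work-up, the Lewis acid may open the oxygen bridge or alkylate the furan without closing ring B, and the two furan faces may not be told apart well enough. The fallback changes the dienophile to a cationic one (ionic Diels–Alder through the acetal) and sets out from 14. Acetalisation with 1,2-bis(trimethylsilyloxy)ethane and catalytic TMSOTf at −78 °C would give methyl (2R,6E)-7-(1,3-dioxolan-2-yl)-6-methyl-2-(5-methylfuran-2-yl)hept-6-enoate F1. Ionisation of F1 with catalytic TMSOTf or TfOH in CH2Cl2 at −78 °C generates an alkoxyallyl cation, a far stronger dienophile than the complexed enal. Because the acetal has no carbonyl conjugation to lose, the equilibrium should lie further toward the bridged acetal, methyl (1R,2R,6R,7R,8R)-7-(1,3-dioxolan-2-yl)-6,8-dimethyl-11-oxatricyclo[6.2.1.0^1,6]undec-9-ene-2-carboxylate F2; use of this cation-accelerated cycloaddition with a furan diene is an extension of its known scope with carbocyclic dienes. Hydrogenation (H2, Pd/C) would give the saturated acetal methyl (1R,2R,6R,7R,8R)-7-(1,3-dioxolan-2-yl)-6,8-dimethyl-11-oxatricyclo[6.2.1.0^1,6]undecane-2-carboxylate F3, and hydrolysis (PPTS, aqueous acetone) comes back to the route at 16.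

2. Step 13 (reductive methylation). Protonation at C5 may occur from the wrong face, the C8 alkoxide may be O-methylated, the ester may be over-reduced, or the enolate may be only partly trapped in ammonia. The fallback separates reduction from alkylation and sets out from 19. Li/NH3 with the C8 hydroxyl as the only proton donor, quenched with NH4Cl and no alkyl halide, would give the saturated ester methyl (4aS,5R,6R,8aS)-5-ethenyl-6-hydroxy-4a,6-dimethyldecahydronaphthalene-1-carboxylate F4 (C4 epimers, which do not matter). The ring fusion can be checked at this stage. The alkoxide enolate is then regenerated with LiN(iPr)2 (2.2 equiv) in THF–DMPU at −78 °C and methylated with MeI from the same equatorial face, which comes back to the route at 21.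

3. Step 5 (enantioselective alkylation). The aggregate stoichiometry may be disturbed, with loss of enantioselectivity, or the unactivated primary iodide may alkylate sluggishly. The fallback uses a covalent auxiliary (Evans alkylation) and sets out from 9. Activation of 9 as its pivaloyl mixed anhydride and acylation of lithiated (R)-4-benzyloxazolidin-2-one would give (R)-4-benzyl-3-[2-(5-methylfuran-2-yl)acetyl]oxazolidin-2-one F5. Its sodium enolate (NaN(SiMe3)2, THF, −78 °C) is alkylated with 6 on the face away from the benzyl group to give (4R)-4-benzyl-3-[(2R,6E)-8-[(tert-butyldimethylsilyl)oxy]-6-methyl-2-(5-methylfuran-2-yl)oct-6-enoyl]oxazolidin-2-one F6. Methanolysis with MeOMgBr at 0 °C releases the auxiliary and comes back to the route at 12.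

Further compounds
F1 | step 9 | methyl (2R,6E)-7-(1,3-dioxolan-2-yl)-6-methyl-2-(5-methylfuran-2-yl)hept-6-enoate | Cc1ccc(o1)[C@H](C(=O)OC)CCC/C(C)=C/C1OCCO1
F2 | step 9 | methyl (1R,2R,6R,7R,8R)-7-(1,3-dioxolan-2-yl)-6,8-dimethyl-11-oxatricyclo[6.2.1.0^1,6]undec-9-ene-2-carboxylate | C1(OCCO1)[C@@H]2[C@@]3(C)CCC[C@@H](C(=O)OC)[C@]34C=C[C@@]2(C)O4
F3 | step 9 | methyl (1R,2R,6R,7R,8R)-7-(1,3-dioxolan-2-yl)-6,8-dimethyl-11-oxatricyclo[6.2.1.0^1,6]undecane-2-carboxylate | C1(OCCO1)[C@@H]2[C@@]3(C)CCC[C@@H](C(=O)OC)[C@]34CC[C@@]2(C)O4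
F4 | step 13 | methyl (4aS,5R,6R,8aS)-5-ethenyl-6-hydroxy-4a,6-dimethyldecahydronaphthalene-1-carboxylate (C1 epimers) | C=C[C@@H]1[C@@]2(C)CCCC(C(=O)OC)[C@@H]2CC[C@@]1(C)O
F5 | step 5 | (R)-4-benzyl-3-[2-(5-methylfuran-2-yl)acetyl]oxazolidin-2-one | Cc1ccc(CC(=O)N2[C@H](Cc3ccccc3)COC2=O)o1
F6 | step 5 | (4R)-4-benzyl-3-[(2R,6E)-8-[(tert-butyldimethylsilyl)oxy]-6-methyl-2-(5-methylfuran-2-yl)oct-6-enoyl]oxazolidin-2-one | Cc1ccc(o1)[C@H](C(=O)N1[C@H](Cc2ccccc2)COC1=O)CCC/C(C)=C/CO[Si](C)(C)C(C)(C)C
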